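## Structural features

The target is a sesquiterpene diester built on a cyclobutane (C1–C2–C8–C7) whose two diagonals are both bridged. C1 and C8 carry the three-carbon enone unit C11(=O)–C10=C9(CH3), giving a verbenone-like bicyclo[3.1.1]heptenone. C2 (bearing CH3) and C7 carry the four-carbon chain C3–C4–C5(O)–C6(CH3)(C14H2O), giving a seven-membered ring. C1, C2, C7 and C8 are locked by the cage, and next to C7 stand the quaternary C6 and the carbinol C5. The C5 oxygen is trans to C14 and cis to the C6 methyl, and C14 lies on the same face of C7 as C1 and the carbonyl. The fragile groups are the two angelates (Z to E isomerisation with acid, base, heat or nucleophiles) and the strained C1–C2 bond, which sits beta to the ketone and is opened by acid. The real difficulty is closing the cyclobutane at the quaternary C2 and tying the cage configuration to C5/C6. The key step uses the fact that the cyclohexenone ring (C1, C11, C10, C9, C8, C7) is cis-fused across C7–C8 of the seven-membered ring, with the C14 oxygen one atom away from C7 on the C1 face, so that it can anchor the diene.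

## Logic of the disconnections

29 is cut at the two ester C–O bonds to 26 and two equivalents of 27. The angelates are the most fragile groups, so they go on last. The forward step must acylate a hindered secondary and a neopentyl primary alcohol without Z to E isomerisation.

26 is traced to 25 by re-forming two carbonate C–O bonds. The carbonate holds both oxygens in a non-nucleophilic form for the step that precedes it and is removed by mild base.

25 is cut at C1–C2 to 23, through 24. This removes the cyclobutane and the cage strain and leaves a cis-fused bicycle. The forward step must make a strained ring at a quaternary carbon: the C2 cation has to be taken by C1 before it loses a proton, and the product must be kept from acid.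

23 goes back to 22 (C2–Cl to C2–OH) and 22 to 21 (carbonate C–O bonds). These are functional-group changes that place a leaving group on C2 only after the diol is masked.

21 is traced through 20 to 19 by removing the C9=C10 unsaturation and restoring the Si–O bonds. The enone then comes from the bridged silyl enol ether, which fixes where the double bond forms; the forward oxidation must use that regiochemistry.

19 is cut at C2–CH3 to 17 and 18. C2 becomes the ketone that activated the dienophile. The forward addition must take the ketone and leave the silyl enol ether, which masks C11.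

17 is cut at C1–C7 and C8–C9 to 16. One step builds the six-membered ring and three stereocentres; the forward step must add to the face of C7=C8 that carries C14.

16 is cut at its two Si–O bonds to 11, 12 and 13, through 14 and 15. The tether is assembled from an alcohol, an enolate and a dichlorosilane; the forward step needs the kinetic, cross-conjugated enolate of 12.

11 is traced through 10, 9 and 8 to 7. The enone oxygen at C2 is removed and C7=C8 is traced to a C7 ketone, a 1,3-transposition in reverse. This exposes the 1,3-dioxygen pattern of a dione around C6. The forward sequence needs enolisation toward C8 only (C6 is quaternary) and oxidation at C2 only.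

7 is traced through 6 to 5 by removing the hydride at C5 and the silyl groups. All chirality then rests on one reduction of an achiral dione. The forward step must choose one of two enantiotopic carbonyls and deliver hydride on the face of the hydroxymethyl group.

5 is cut at C6–C14 to 3 and 4 (aldol), and 3 at C6–CH3 to 1 and 2 (alkylation).

## Other disconnections considered

Alternative 1: The cut is C9=C10, by an aldol condensation of the achiral diketone A1. In the forward step a cinchona-derived primary amine with CF3CO2H forms an enamine on one acetonyl arm; this attacks the other ketone and dehydrates to A2, setting C7.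
- In its favour: the step is catalytic, starts from an achiral compound and fixes the first stereocentre early and cheaply. On steps to the first stereocentre it is the better of the two plans.
- Against it: A2 carries two methyl groups on C6, so the C14 oxygen is missing. Adding it later means oxidising one of two diastereotopic methyls; placing it earlier makes C6 stereogenic, and A1 is then no longer achiral.
- Against it: C8–C2, C1–C2, the seven-membered ring and C5 all remain. Both cyclobutane bonds must be made to one ketone carbon.
- Comparison: the chosen plan makes two skeletal bonds and three centres in its key step, with the face tied to C6. Alternative 1 makes one bond and one centre. The cyclobutane problem is not eased.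

Alternative 2: The cut is C1–C2, seen as a 1,2-shift. In the forward step Bu4NF frees the bridgehead alkoxide of the norbornene mesylate A3 (silyl group assumed to be triethylsilyl). C2 migrates from C11 to C1 as the endo mesylate leaves, giving the acetonide A4.
- In its favour: the cyclobutane is made by an anionic, irreversible shift driven by formation of the ketone and loss of mesylate. This is a sounder answer to the ring strain than the cationic closure of the chosen plan, and on this point alternative 2 is the better.
- In its favour: the enone arrives in the same step.
- Against it: A3 needs a 5,5-disubstituted silyloxycyclopentadiene and a cycloaddition that sets C7 against C5/C6, closes the seven-membered ring and places the leaving group endo. There is no element as direct as a tether for these selectivities.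
- Comparison: the step count is expected to be similar or higher. The chosen plan is stronger on facial control, alternative 2 on the final ring closure.

Alternative 3: The cut is C6–C7. In the forward step Me3SiOTf activates the trisubstituted epoxide of A5 and the enol ether carbon attacks the tertiary epoxide carbon with inversion, closing the seven-membered ring to A6.
- In its favour: a Sharpless epoxidation sets C5 and C6 by reagent control. That is better founded than the enzyme-dependent reduction of the chosen plan, and carvone supplies C8 from the chiral pool.
- Against it: A6 has the carbonyl on the carbon that must become C1 and the methyl on the carbon that must become C11. The target has C11=O and the methyl on C9, so no functional-group change repairs this.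
- Against it: as written, the ring fusion of A6 is on the face of C7 anti to C14 (C7 and C8 are both opposite to the target relative to C5/C6), so the later cage would be the wrong diastereomer.
- Against it: opening at the tertiary epoxide carbon competes with rearrangement of the epoxide, and the cyclobutane is still unmade.
- Comparison: equal or better for C5/C6, weaker on constitution and on the C6/C7 relationship, which the tether of the chosen plan enforces.

Key step: step 10

Assumptions and corrections (remarks on the chemistry):
- Structures 16 and 17 as drawn agree with 29 at C5, C6, C7 and C8. C9 of 17 and C2 of 19–24 are transient centres and are erased later.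
- A ketoreductase giving the (2S,3R) diol 6 is assumed to be found by screening a commercial panel.
- The C2 leaving group is a chloride set before enolisation, because an amide base would cleave a tertiary trifluoroacetate.
- The silyl ethers at O5 and O14 are replaced by a cyclic carbonate before the C2 cation is formed, because ether-type oxygens would trap it (five- or six-membered cyclic ether).
- Silicon left on O14 by the enone-forming step is removed with HF in the same operation.

Step 1
Reactants: 1 cycloheptane-1,3-dione; 2 iodomethane
Product: 3 2-methylcycloheptane-1,3-dione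
Conditions: K2CO3, acetone, reflux
Reagents that add atoms: iodomethane CI
Why: C-alkylation of the stabilised 1,3-dicarbonyl enolate; the seven-membered dione is largely in the diketo form, which favours carbon over oxygen, and one equivalent of 2 limits double methylation.

Step 2
Reactants: 3 2-methylcycloheptane-1,3-dione; 4 formaldehyde
Product: 5 2-(hydroxymethyl)-2-methylcycloheptane-1,3-dione
Conditions: 37% aq CH2O, Et3N (cat.), THF, rt
Reagents that add atoms: formaldehyde C=O
Why: Aldol addition of the 2-substituted dione to formaldehyde creates the quaternary carbon C6; excess aldehyde and a weak base hold back the retro-aldol, and the product is still achiral.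

Step 3
Reactants: 5 2-(hydroxymethyl)-2-methylcycloheptane-1,3-dione
Product: 6 (2S,3R)-3-hydroxy-2-(hydroxymethyl)-2-methylcycloheptan-1-one (hydroxyl trans to hydroxymethyl, cis to methyl)
Conditions: ketoreductase (panel enzyme), NADP+ (cat.), iPrOH, phosphate buffer pH 7, 30 °C
Reagents that add atoms: none
Why: Enzymatic desymmetrising mono-reduction of a prochiral 2,2-disubstituted 1,3-dione, a known reaction class that stops at the hydroxy ketone; the enzyme picks one enantiotopic carbonyl and one face, which sets C5 and thereby fixes C6.

Step 4
Reactants: 6 (2S,3R)-3-hydroxy-2-(hydroxymethyl)-2-methylcycloheptan-1-one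
Product: 7 (2S,3R)-3-(tert-butyldimethylsilyloxy)-2-[(tert-butyldimethylsilyloxy)methyl]-2-methylcycloheptan-1-one
Conditions: TBSOTf, 2,6-lutidine, CH2Cl2, −78 → 0 °C
Reagents that add atoms: tert-butyldimethylsilyl triflate CC(C)(C)[Si](C)(C)OS(=O)(=O)C(F)(F)F
Why: Silylation of both hydroxyls with the triflate, needed for the hindered secondary one; prompt capping also blocks the retro-aldol of the beta-hydroxy ketone.

Step 5
Reactants: 7 bis-silyl ketone
Product: 8 (6R,7S)-6-(tert-butyldimethylsilyloxy)-7-[(tert-butyldimethylsilyloxy)methyl]-7-methylcyclohept-1-en-1-yl trifluoromethanesulfonate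
Conditions: KN(SiMe3)2, PhNTf2, THF, −78 °C
Reagents that add atoms: N-phenylbis(trifluoromethanesulfonimide) O=S(=O)(N(c1ccccc1)S(=O)(=O)C(F)(F)F)C(F)(F)F
Why: Enol triflate formation; C6 is quaternary, so the ketone can enolise only toward C8 and the C7=C8 bond is placed without ambiguity.

Step 6
Reactants: 8 enol triflate
Product: 9 (3S,4R)-4-(tert-butyldimethylsilyloxy)-3-[(tert-butyldimethylsilyloxy)methyl]-3-methylcyclohept-1-ene
Conditions: Pd(OAc)2 (cat.), PPh3, HCO2H, Bu3N, DMF, 60 °C
Reagents that add atoms: none
Why: Palladium-catalysed formate reduction of an enol triflate: oxidative addition to zerovalent palladium, formate exchange, loss of CO2 and reductive elimination of C–H.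

Step 7
Reactants: 9 cycloheptene
Product: 10 (4S,5R)-5-(tert-butyldimethylsilyloxy)-4-[(tert-butyldimethylsilyloxy)methyl]-4-methylcyclohept-2-en-1-one
Conditions: Rh2(cap)4 (cap = caprolactamate, cat.), tBuOOH, K2CO3, CH2Cl2, rt
Reagents that add atoms: tert-butyl hydroperoxide CC(C)(C)OO
Why: Allylic oxidation of a cycloalkene to the enone; the only allylic hydrogens are on C2 (C6 is quaternary), and the allyl radical is trapped at the unhindered C2 end, not at the neopentyl C7 end.

Step 8
Reactants: 10 bis-silyl enone
Product: 11 (4S,5R)-5-(tert-butyldimethylsilyloxy)-4-(hydroxymethyl)-4-methylcyclohept-2-en-1-one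
Conditions: HF·pyridine, pyridine, THF, 0 °C
Reagents that add atoms: none
Why: Selective desilylation: the primary silyl ether is cleaved much faster than the secondary one, which is shielded by the quaternary centre.

Step 9
Reactants: 11 enone alcohol; 12 (E)-pent-3-en-2-one; 13 dichlorodiisopropylsilane
Product: 16 (4S,5R)-5-(tert-butyldimethylsilyloxy)-4-({[diisopropyl((3E)-penta-1,3-dien-2-yloxy)silyl]oxy}methyl)-4-methylcyclohept-2-en-1-one, via lithium dienolate 14 (not isolated), via chlorosilyl dienol ether 15 (not isolated)
Conditions: 12, LiN(iPr)2, THF, −78 °C; 13, −78 °C; then 11, imidazole, −78 → 0 °C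
Reagents that add atoms: (E)-pent-3-en-2-one C/C=C/C(C)=O; dichlorodiisopropylsilane CC(C)[Si](Cl)(Cl)C(C)C
Why: Kinetic alpha′-deprotonation gives the cross-conjugated dienolate, which is silylated on oxygen by one Si–Cl bond; the neopentyl alcohol then displaces the second chloride, the usual stepwise assembly of a mixed silyl acetal tether.

Step 10
Reactants: 16 tethered cycloheptenone
Product: 17 cis-fused bicyclic ketone with bridged silyl enol ether (C10=C11–O–Si–O–C14; H7, H8 and H9 on one face)
Conditions: PhMe (0.01 M), BHT, Et3N (cat.), sealed tube, 170 °C
Reagents that add atoms: none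
Why: Heating folds the 2-silyloxy diene, held through the O11–Si–O14 link, over C7=C8, and a concerted, suprafacial but asynchronous [4+2] forms C1–C7 and C8–C9 (type 2 intramolecular Diels–Alder, the tether leaving from the 2-position of the diene). The closest known reactions are type 2 intramolecular Diels–Alder reactions of 2-silyloxy dienes that give bridgehead enol ethers, and cycloadditions through temporary silicon tethers. The cyclohexene ring (C1, C11, C10, C9, C8, C7) is closed by the cycloaddition itself and is cis-fused because both new bonds form on one face of the cis ring alkene. The eight-membered dioxasilacycle (O, Si, O, C14, C6, C7, C1, C11) closes at the same time as the five-atom bridge of a bicyclo[5.3.1] system with the C10=C11 bond at the bridgehead. C7 and C8 are set by the tether: the diene can reach only the face of C7 that carries C14, so C1 ends syn to C14 as the cage requires. C9 follows from the endo arrangement that the short tether imposes (C6 and the ketone C2 under the diene) together with the E diene, and it is erased later. The critical selectivity is the face of C7=C8, which the tether secures. The regiochemistry (CH2 terminus to the beta carbon C7) is secured by tether length and matches the polarity of the diene and enone.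

Step 11
Reactants: 17 bridged silyl enol ether ketone; 18 methylmagnesium bromide
Product: 19 C2 tertiary alcohol of 17 (mixture at C2)
Conditions: MeMgBr, CeCl3, THF, −78 → −20 °C
Reagents that add atoms: methylmagnesium bromide C[Mg]Br
Why: Cerium-mediated 1,2-addition to a hindered, enolisable ketone; C11 stays masked as the silyl enol ether, and the new C2 centre is of no consequence because it is ionised later.

Step 12
Reactants: 19 tertiary alcohol
Product: 21 enone triol (C11=O, C9=C10; free hydroxyls on C2, C5 and C14), via acetoxysilyl enone 20 (not isolated)
Conditions: Pd(OAc)2 (1.1 equiv), MeCN, 40 °C; then 48% aq HF, MeCN, rt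
Reagents that add atoms: none
Why: Saegusa–Ito oxidation: acetate takes silicon from the enol oxygen, and the palladium enolate at C10 can eliminate only the beta-hydrogen on C9, so the C9=C10 enone forms with fixed regiochemistry; HF then removes the silicon left on O14 and the silyl ether on O5.

Step 13
Reactants: 21 enone triol
Product: 22 cyclic carbonate of the O5/O14 diol (C2 hydroxyl free)
Conditions: CDI, DMAP (cat.), PhMe, 60 °C
Reagents that add atoms: 1,1′-carbonyldiimidazole O=C(n1ccnc1)n1ccnc1
Why: A 1,3-diol closes to the six-membered carbonate while the tertiary alcohol is inert; the carbonate oxygens are too poor as nucleophiles to capture the later C2 cation, and the group tolerates a hindered amide base.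

Step 14
Reactants: 22 tertiary alcohol carbonate
Product: 23 C2 tertiary chloride (mixture at C2)
Conditions: HCl (4 M in dioxane), CH2Cl2, 0 °C
Reagents that add atoms: hydrogen chloride Cl
Why: Unimolecular substitution of a tertiary alcohol by chloride; alkenes formed by elimination are returned to the tertiary chloride by Markovnikov addition of the excess HCl.

Step 15
Reactants: 23 tertiary chloride
Product: 25 cage carbonate (tricyclic enone with the C1–C2 bond closed), via silyl dienol ether 24 (not isolated)
Conditions: LiN(SiMe3)2, Me3SiCl, THF, −78 °C; then TiCl4, 2,6-di-tert-butylpyridine, CH2Cl2, −78 °C; cold aq NaHCO3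
Reagents that add atoms: none
Why: Proposed new method: kinetic alpha′-deprotonation (C10 is blocked by the enone) gives the cross-conjugated silyl dienol ether 24; TiCl4 then abstracts chloride and the C2 cation is taken by C1 on the only face the cis ring fusion offers, which fixes C1 and C2, silicon leaving as Me3SiCl. The closest known reaction type is the Lewis-acid-mediated alpha-tert-alkylation of silyl enol ethers by tertiary alkyl chlorides (a Mukaiyama-type SN1 alkylation), which has not been used to close a four-membered ring. The cage strain is offset only by binding of the product ketone to the Lewis acid, so the step is run and quenched cold under kinetic control.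

Step 16
Reactants: 25 cage carbonate
Product: 26 cage diol (C5 and C14 hydroxyls)
Conditions: K2CO3, MeOH, 0 °C → rt
Reagents that add atoms: none
Why: Methanolysis of a cyclic carbonate; the cage enone has no enolisable alpha′-hydrogen (C1 is a bridgehead) and tolerates mild base.

Step 17
Reactants: 26 cage diol; 27 angelic acid
Product: 29 CNP0240716.2 (target), via mixed anhydride 28 (not isolated)
Conditions: 27, 2,4,6-Cl3C6H2COCl, Et3N, PhMe, rt; then 26, PhMe, 80 °C
Reagents that add atoms: angelic acid C/C=C(/C)C(=O)O
Why: Yamaguchi-type esterification through the mixed anhydride; the alcohols attack the less hindered angeloyl carbonyl, and leaving out a nucleophilic catalyst avoids the addition–elimination path that turns angelate into tiglate.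

Compound list
1 | cycloheptane-1,3-dione | O=C1CCCCC(=O)C1 | starting material
2 | iodomethane | CI | starting material
3 | 2-methylcycloheptane-1,3-dione | CC1C(=O)CCCCC1=O | intermediate
4 | formaldehyde | C=O | starting material
5 | 2-(hydroxymethyl)-2-methylcycloheptane-1,3-dione | CC1(CO)C(=O)CCCCC1=O | intermediate
6 | (2S,3R)-3-hydroxy-2-(hydroxymethyl)-2-methylcycloheptan-1-one | C1CC(=O)[C@@](C)(CO)[C@H](O)CC1 | intermediate
7 | (2S,3R)-3-(tert-butyldimethylsilyloxy)-2-[(tert-butyldimethylsilyloxy)methyl]-2-methylcycloheptan-1-one | C1CC(=O)[C@@](C)(CO[Si](C)(C)C(C)(C)C)[C@H](O[Si](C)(C)C(C)(C)C)CC1 | intermediate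
8 | (6R,7S)-6-(tert-butyldimethylsilyloxy)-7-[(tert-butyldimethylsilyloxy)methyl]-7-methylcyclohept-1-en-1-yl trifluoromethanesulfonate | C1C=C(OS(=O)(=O)C(F)(F)F)[C@@](C)(CO[Si](C)(C)C(C)(C)C)[C@H](O[Si](C)(C)C(C)(C)C)CC1 | intermediate
9 | (3S,4R)-4-(tert-butyldimethylsilyloxy)-3-[(tert-butyldimethylsilyloxy)methyl]-3-methylcyclohept-1-ene | C1C=C[C@@](C)(CO[Si](C)(C)C(C)(C)C)[C@H](O[Si](C)(C)C(C)(C)C)CC1 | intermediate
10 | (4S,5R)-5-(tert-butyldimethylsilyloxy)-4-[(tert-butyldimethylsilyloxy)methyl]-4-methylcyclohept-2-en-1-one | O=C1C=C[C@@](C)(CO[Si](C)(C)C(C)(C)C)[C@H](O[Si](C)(C)C(C)(C)C)CC1 | intermediate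
11 | (4S,5R)-5-(tert-butyldimethylsilyloxy)-4-(hydroxymethyl)-4-methylcyclohept-2-en-1-one | O=C1C=C[C@@](C)(CO)[C@H](O[Si](C)(C)C(C)(C)C)CC1 | intermediate
12 | (E)-pent-3-en-2-one | C/C=C/C(C)=O | starting material
13 | dichlorodiisopropylsilane | CC(C)[Si](Cl)(Cl)C(C)C | starting material
14 | lithium (3E)-penta-1,3-dien-2-olate | [Li]OC(=C)/C=C/C | intermediate
15 | chloro(diisopropyl)[(3E)-penta-1,3-dien-2-yloxy]silane | CC(C)[Si](Cl)(C(C)C)OC(=C)/C=C/C | intermediate
16 | (4S,5R)-5-(tert-butyldimethylsilyloxy)-4-({[diisopropyl((3E)-penta-1,3-dien-2-yloxy)silyl]oxy}methyl)-4-methylcyclohept-2-en-1-one | O=C1C=C[C@@](C)(CO[Si](C(C)C)(C(C)C)OC(=C)/C=C/C)[C@H](O[Si](C)(C)C(C)(C)C)CC1 | intermediate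
17 | cis-fused bicyclic ketone with diisopropylsilylene-bridged enol ether (endo adduct; H7, H8, H9 cis; C1 syn to C14) | O=C1[C@H]2[C@@H](C)C=C3C[C@H]2[C@@](C)(CO[Si](C(C)C)(C(C)C)O3)[C@H](O[Si](C)(C)C(C)(C)C)CC1 | intermediate
18 | methylmagnesium bromide | C[Mg]Br | starting material
19 | C2 tertiary alcohol of 17 (C2 methyl carbinol, mixture at C2) | CC1(O)[C@H]2[C@@H](C)C=C3C[C@H]2[C@@](C)(CO[Si](C(C)C)(C(C)C)O3)[C@H](O[Si](C)(C)C(C)(C)C)CC1 | intermediate
20 | enone with acetoxy(diisopropyl)silyl ether on O14 and silyl ether on O5 | CC1(O)[C@H]2C(C)=CC(=O)C[C@H]2[C@@](C)(CO[Si](C(C)C)(C(C)C)OC(C)=O)[C@H](O[Si](C)(C)C(C)(C)C)CC1 | intermediate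
21 | enone triol (cis-fused bicycle; hydroxyls on C2, C5, C14) | CC1(O)[C@H]2C(C)=CC(=O)C[C@H]2[C@@](C)(CO)[C@H](O)CC1 | intermediate
22 | enone tertiary alcohol with O5/O14 cyclic carbonate | CC1(O)[C@H]2C(C)=CC(=O)C[C@H]2[C@@](C)(COC3=O)[C@H](O3)CC1 | intermediate
23 | enone tertiary chloride with O5/O14 cyclic carbonate | CC1(Cl)[C@H]2C(C)=CC(=O)C[C@H]2[C@@](C)(COC3=O)[C@H](O3)CC1 | intermediate
24 | cross-conjugated trimethylsilyl dienol ether of 23 (C1=C11) | CC1(Cl)[C@H]2C(C)=CC(O[Si](C)(C)C)=C[C@H]2[C@@](C)(COC3=O)[C@H](O3)CC1 | intermediate
25 | tricyclic cage enone, O5/O14 cyclic carbonate | O=C1OC[C@]2(C)[C@@H]3[C@H]4C(=O)C=C(C)[C@@H]3[C@@]4(C)CC[C@H]2O1 | intermediate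
26 | tricyclic cage enone diol | OC[C@]1(C)[C@@H]2[C@H]3C(=O)C=C(C)[C@@H]2[C@@]3(C)CC[C@H]1O | intermediate
27 | angelic acid, (Z)-2-methylbut-2-enoic acid | C/C=C(/C)C(=O)O | starting material
28 | angelic 2,4,6-trichlorobenzoic anhydride | C/C=C(/C)C(=O)OC(=O)c1c(Cl)cc(Cl)cc1Cl | intermediate
29 | CNP0240716.2, the bis-angelate | C/C=C(/C)C(=O)OC[C@]1(C)[C@@H]2[C@H]3C(=O)C=C(C)[C@@H]2[C@@]3(C)CC[C@H]1OC(=O)/C(C)=C\C | target

Total step count: 17. Longest linear sequence: 17 steps, from 1 to 29; compounds 2, 4, 12, 13, 18 and 27 enter as reagents.

Least certain steps

Step 15 (new method).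
- Most likely failure: the C2 cation loses a proton (toward C3, the methyl, or C8, where a conjugated dienone results) or takes a hydride from C8 before C1 can close the strained ring.
- Second failure: acid left after the closure reopens the C1–C2 bond. Starting from the chloride and the enol ether, the closure is not downhill without the Lewis acid bound to the product, so it cannot be run under equilibrating conditions.
- Fallback (known reactions only), from 22 back to 25. The strain is paid for by loss of nitrogen, and no cation is met after the first step. The tertiary alcohol is converted with Me3SiN3 and BF3·OEt2 into the tertiary azide F1. Staudinger reduction (PPh3, then water) gives the tertiary amine F2. Bromination at C1 with PhNMe3Br3 in THF, the amine being protonated by the HBr formed, gives the bromo ammonium salt F3. K2CO3 in MeCN then closes the C1–N bond to the bridged pyrrolidine F4; only the C2 epimer with nitrogen on the C1 face can close. Nitrogen deletion of the secondary amine through its 1,1-diazene (PhI(OH)OTs, ammonium carbamate, CF3CH2OH, 80 °C) expels N2, and the C1/C2 radical pair collapses to 25.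

Step 10 (key step).
- Most likely failure: no cycloaddition at temperatures the silyl dienol ether survives, because the beta carbon C7 is neopentyl and a cycloheptenone is a modest dienophile.
- Other failures: transfer of silicon to adventitious nucleophiles, and isomerisation of the diene.
- Fallback, from 11 back to 17: the same two bonds are made stepwise by anionic conjugate additions. 11 is deprotonated with LiN(SiMe3)2 to the lithium alkoxide F5. Addition of 14 gives a first conjugate addition of its CH2 terminus to C7, delivered syn to the lithium alkoxide on C14. The resulting C8 enolate adds to the pendant enone at C9, giving the dilithium enolate alkoxide F6. Both oxygens are then captured with 13 to give 17, or its C9 epimer F7, which converges with 17 at 20.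

Step 3.
- Most likely failure: no panel enzyme gives the trans diol with useful enantioselectivity, since the preferred face toward a free hydroxymethyl group cannot be predicted.
- Fallback, from 5 back to 6: hydroxyl-directed reduction with Me4NBH(OAc)3 in MeCN/AcOH at −20 °C. Hydride is delivered from the boron bound to the hydroxymethyl oxygen, so the trans diol forms, as 6 together with its enantiomer F8. The enantiomers are separated by chromatography on a chiral stationary phase, at this stage or as 7.

Step 7.
- Most likely failure: poor regiocontrol in trapping the allyl radical (oxidation at C7 with double-bond shift), or over-oxidation.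
- Fallback, from 7 back to 10, a Wharton transposition. Dehydrogenation of 7 with IBX in DMSO at 70 °C gives the enone F9; only the C8 side can react. H2O2 and NaOH in MeOH give the epoxy ketone F10. N2H4·H2O with catalytic AcOH in MeOH gives the transposed allylic alcohol F11. MnO2 in CH2Cl2 gives 10.

Further compounds
F1 | step 15 | tertiary azide at C2, enone carbonate | CC1(N=[N+]=[N-])[C@H]2C(C)=CC(=O)C[C@H]2[C@@](C)(COC3=O)[C@H](O3)CC1
F2 | step 15 | tertiary amine at C2, enone carbonate | CC1(N)[C@H]2C(C)=CC(=O)C[C@H]2[C@@](C)(COC3=O)[C@H](O3)CC1
F3 | step 15 | C1 bromo ketone of F2 as hydrobromide | CC1(N)[C@H]2C(C)=CC(=O)C(Br)[C@H]2[C@@](C)(COC3=O)[C@H](O3)CC1.Br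
F4 | step 15 | bridged pyrrolidine (C1–N–C2), enone carbonate | O=C1OC[C@]2(C)[C@@H]3[C@H](N4)C(=O)C=C(C)[C@@H]3[C@@]4(C)CC[C@H]2O1
F5 | step 10 | lithium alkoxide of 11 | O=C1C=C[C@@](C)(CO[Li])[C@H](O[Si](C)(C)C(C)(C)C)CC1
F6 | step 10 | dilithium C11 enolate C14 alkoxide of the double conjugate adduct | O=C1[C@H]2[C@@H](C)C=C(O[Li])C[C@H]2[C@@](C)(CO[Li])[C@H](O[Si](C)(C)C(C)(C)C)CC1
F7 | step 10 | C9 epimer of 17 | O=C1[C@H]2[C@H](C)C=C3C[C@H]2[C@@](C)(CO[Si](C(C)C)(C(C)C)O3)[C@H](O[Si](C)(C)C(C)(C)C)CC1
F8 | step 3 | (2R,3S)-3-hydroxy-2-(hydroxymethyl)-2-methylcycloheptan-1-one, enantiomer of 6 | C1CC(=O)[C@](C)(CO)[C@@H](O)CC1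
F9 | step 7 | (6R,7S)-6-(tert-butyldimethylsilyloxy)-7-[(tert-butyldimethylsilyloxy)methyl]-7-methylcyclohept-2-en-1-one | C1=CC(=O)[C@@](C)(CO[Si](C)(C)C(C)(C)C)[C@H](O[Si](C)(C)C(C)(C)C)CC1
F10 | step 7 | 2,3-epoxide of F9 | C12OC1C(=O)[C@@](C)(CO[Si](C)(C)C(C)(C)C)[C@H](O[Si](C)(C)C(C)(C)C)CC2
F11 | step 7 | (4S,5R)-5-(tert-butyldimethylsilyloxy)-4-[(tert-butyldimethylsilyloxy)methyl]-4-methylcyclohept-2-en-1-ol | OC1C=C[C@@](C)(CO[Si](C)(C)C(C)(C)C)[C@H](O[Si](C)(C)C(C)(C)C)CC1
A1 | alternative 1 | 4-{2-[2-(2-(2-methyl-1,3-dioxolan-2-yl)ethyl)-1,3-dioxolan-2-yl]propan-2-yl}heptane-2,6-dione | CC(=O)CC(CC(C)=O)C(C)(C)C1(OCCO1)CCC2(C)OCCO2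
A2 | alternative 1 | 5-substituted 3-methylcyclohex-2-enone with C7 set | CC1=CC(=O)C[C@H](C1)C(C)(C)C2(OCCO2)CCC3(C)OCCO3
A3 | alternative 2 | tricyclic norbornene with bridgehead triethylsilyl ether and endo mesylate, acetonide | CC1(C)OC[C@]2(C)[C@@H]3[C@@H](OS(C)(=O)=O)[C@@]4(O[Si](CC)(CC)CC)C=C(C)[C@@H]3[C@@]4(C)CC[C@H]2O1
A4 | alternative 2 | acetonide of the tricyclic enone diol | CC1(C)OC[C@]2(C)[C@@H]3[C@H]4C(=O)C=C(C)[C@@H]3[C@@]4(C)CC[C@H]2O1
A5 | alternative 3 | carvone-type trimethylsilyl dienol ether with tethered trisubstituted epoxide | CC(C)(C)[Si](C)(C)OC[C@@]1(C)O[C@@H]1CCC2(OCCO2)[C@@H]3CC=C(C)C(O[Si](C)(C)C)=C3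
A6 | alternative 3 | cis-fused bicyclic enone with C5 hydroxyl and quaternary C6 | CC(C)(C)[Si](C)(C)OC[C@]1(C)[C@H]2C(=O)C(C)=CC[C@H]2C3(OCCO3)CC[C@H]1O
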